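**Retrosynthetic overview**

1. Target 16 ⇐ 14 by global deprotection (two TBS ethers, one dioxolane); no bond to C7 or C8 is touched.
2. 14 ⇐ (Z)-enol ether 12 by the proposed new step: reagent-controlled asymmetric syn-hydroboration/oxidation, which forms the C7–O bond and sets both stereocentres (C7, C8) at once.
3. 12 ⇐ (Z)-enoate 10 ⇐ aldol/dehydration of aryloxyacetate 4 with aldehyde 6 (C7–C8 bond).
4. 4 ⇐ acetosyringone 1 + ethyl bromoacetate 2 (C8–O–aryl bond), then ketal; 6 ⇐ vanillin 5.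
5. Rings: both benzene rings are bought; the only ring made is the temporary dioxolane (step 2), opened again in step 9.

Assumption: the target SMILES is read as (7R,8S) = (1R,2S), the erythro isomer (C7 = benzylic CHOH, C8 = CH–OAr, C9 = CH2OH); common reagents (TBSCl, LDA, DIBAL-H, IpcBH2 and the like) are bought and not numbered.

Abbreviations in step names: ArA = 4-[(tert-butyldimethylsilyl)oxy]-3-methoxyphenyl; ArB = 2,6-dimethoxy-4-(2-methyl-1,3-dioxolan-2-yl)phenyl.

**Step 1**
Reactants: 1 acetosyringone; 2 ethyl bromoacetate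
Product: 3 ethyl 2-(4-acetyl-2,6-dimethoxyphenoxy)acetate
Conditions: K2CO3, acetone, reflux
Reagents that add atoms: none
Why: Williamson ether synthesis (SN2) of the acidic phenoxide on a reactive α-bromo ester; the ketone is untouched.

**Step 2**
Reactants: 3 ethyl 2-(4-acetyl-2,6-dimethoxyphenoxy)acetate
Product: 4 ethyl 2-(ArB-oxy)acetate (dioxolane ketal of 3)
Conditions: TMSOCH2CH2OTMS, TMSOTf (cat.), CH2Cl2, −20 °C → rt
Reagents that add atoms: 1,2-bis(trimethylsilyloxy)ethane, C[Si](C)(C)OCCO[Si](C)(C)C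
Why: Noyori ketalisation masks the acetyl group against LDA, DIBAL-H and borane without transesterifying the ethyl ester.

**Step 3**
Reactants: 5 vanillin
Product: 6 4-[(tert-butyldimethylsilyl)oxy]-3-methoxybenzaldehyde
Conditions: TBSCl, imidazole, DMF, rt
Reagents that add atoms: tert-butyldimethylsilyl chloride, CC(C)(C)[Si](C)(C)Cl
Why: Standard phenol silylation; the aryl TBS ether survives LDA at −78 °C, DBU, DIBAL-H and borane and is removed by fluoride.

**Step 4**
Reactants: 4 ethyl 2-(ArB-oxy)acetate; 6 4-[(tert-butyldimethylsilyl)oxy]-3-methoxybenzaldehyde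
Product: 8 ethyl 3-ArA-2-(ArB-oxy)-3-hydroxypropanoate (racemic erythro/threo mixture), via lithium enolate 7 (not isolated)
Conditions: LDA, THF, −78 °C; then 6, −78 °C; AcOH quench
Reagents that add atoms: lithium diisopropylamide, CC(C)N([Li])C(C)C (Li of 7 only)
Why: Lithium ester-enolate aldol addition, the classical entry to β-O-4 skeletons, forms C7–C8; its stereocentres are erased in step 5, so the diastereomer ratio does not matter.

**Step 5**
Reactants: 8 ethyl 3-ArA-2-(ArB-oxy)-3-hydroxypropanoate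
Product: 10 ethyl (Z)-3-ArA-2-(ArB-oxy)prop-2-enoate, via secondary mesylate 9 (not isolated)
Conditions: MsCl, Et3N, CH2Cl2, 0 °C; then DBU, rt
Reagents that add atoms: methanesulfonyl chloride, CS(=O)(=O)Cl (mesyl group of 9 only)
Why: Mesylation then E1cB elimination converges both aldol diastereomers on the conjugated enoate, whose favoured isomer is Z (ArA trans to CO2Et, cis to OArB) as for other 2-alkoxy- and 2-aryloxycinnamates; the minor E isomer is removed by chromatography.

**Step 6**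
Reactants: 10 ethyl (Z)-3-ArA-2-(ArB-oxy)prop-2-enoate
Product: 11 (Z)-3-ArA-2-(ArB-oxy)prop-2-en-1-ol
Conditions: DIBAL-H, CH2Cl2, −78 °C; Rochelle salt work-up
Reagents that add atoms: none
Why: 1,2-Reduction of the enoate by DIBAL-H gives the allylic alcohol with the alkene geometry kept; ketal and silyl ether are inert at −78 °C.

**Step 7**
Reactants: 11 (Z)-3-ArA-2-(ArB-oxy)prop-2-en-1-ol
Product: 12 (Z)-1-[(tert-butyldimethylsilyl)oxy]-3-ArA-2-(ArB-oxy)prop-2-ene
Conditions: TBSCl, imidazole, DMF, 0 °C → rt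
Reagents that add atoms: tert-butyldimethylsilyl chloride, CC(C)(C)[Si](C)(C)Cl
Why: Silylation of the primary alcohol keeps the O–H from consuming B–H in the next step and masks C9–OH.

**Step 8**
Reactants: 12 (Z)-1-[(tert-butyldimethylsilyl)oxy]-3-ArA-2-(ArB-oxy)prop-2-ene
Product: 14 (1R,2S)-3-[(tert-butyldimethylsilyl)oxy]-1-ArA-2-(ArB-oxy)propan-1-ol, via C7 isopinocampheylborane adduct 13 (not isolated)
Conditions: IpcBH2 [from (−)-α-pinene, freshly liberated from its TMEDA adduct, 1.5 equiv], THF, −25 °C, 36 h; then 3 M NaOAc (aq), 30% H2O2, 0 °C → rt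
Reagents that add atoms: monoisopinocampheylborane from (−)-α-pinene, C[C@@H]1[C@@H](B)C[C@H]2C[C@@H]1C2(C)C (B and isopinocampheyl of 13; H on C8); hydrogen peroxide, OO (O of the new OH)
Why: Proposed new method: reagent-controlled asymmetric hydroboration–oxidation of an acyclic (Z)-β-aryl-α-aryloxy trisubstituted enol ether (lignin β-O-4 type), a substrate class on which it has not been shown; π-donation from the enol-ether oxygen makes C7 the nucleophilic carbon and C8 is fully substituted, so boron goes to benzylic C7 and H to C8; the concerted four-centre syn addition to the Z alkene fixes the relative configuration as erythro (1R*,2S*) whatever the reagent; the chiral pocket of IpcBH2 selects the alkene face (by the empirical Brown model the (+)-α-pinene reagent gives the S carbinol with trisubstituted alkenes, so the (−)-α-pinene reagent is chosen for 1R,2S); oxidation proceeds by stereoretentive B→O 1,2-migration; closest known chemistry is Brown asymmetric hydroboration of 2-methoxy-2-butenes and cyclic enol ethers with Ipc2BH and of 1-arylcycloalkenes with IpcBH2, and racemic BH3 hydroboration of enol ethers.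

**Step 9**
Reactants: 14 (1R,2S)-3-[(tert-butyldimethylsilyl)oxy]-1-ArA-2-(ArB-oxy)propan-1-ol
Product: 16 1-(4-{[(1R,2S)-1,3-dihydroxy-1-(4-hydroxy-3-methoxyphenyl)propan-2-yl]oxy}-3,5-dimethoxyphenyl)ethan-1-one, via desilylated dioxolane triol 15 (not isolated)
Conditions: TBAF (2.5 equiv), THF, 0 °C; then 1 M HCl (aq), rt, 1 h
Reagents that add atoms: water, O (carbonyl O of the acetyl group)
Why: Fluoride cleaves both silyl ethers and dilute aqueous acid hydrolyses the aryl-ketone dioxolane at room temperature; no bond to C7 or C8 is broken, so (1R,2S) is retained.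

**Compound list**

1 | acetosyringone, 1-(4-hydroxy-3,5-dimethoxyphenyl)ethan-1-one | CC(=O)c1cc(OC)c(O)c(OC)c1 | starting material
2 | ethyl bromoacetate | CCOC(=O)CBr | starting material
3 | ethyl 2-(4-acetyl-2,6-dimethoxyphenoxy)acetate | CCOC(=O)COc1c(OC)cc(C(C)=O)cc1OC | intermediate
4 | ethyl 2-[2,6-dimethoxy-4-(2-methyl-1,3-dioxolan-2-yl)phenoxy]acetate | CCOC(=O)COc1c(OC)cc(C2(C)OCCO2)cc1OC | intermediate
5 | vanillin, 4-hydroxy-3-methoxybenzaldehyde | COc1cc(C=O)ccc1O | starting material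
6 | 4-[(tert-butyldimethylsilyl)oxy]-3-methoxybenzaldehyde | COc1cc(C=O)ccc1O[Si](C)(C)C(C)(C)C | intermediate
7 | lithium enolate of 4 (not isolated) | CCOC(O[Li])=COc1c(OC)cc(C2(C)OCCO2)cc1OC | intermediate
8 | ethyl 3-{4-[(tert-butyldimethylsilyl)oxy]-3-methoxyphenyl}-2-[2,6-dimethoxy-4-(2-methyl-1,3-dioxolan-2-yl)phenoxy]-3-hydroxypropanoate, racemic erythro/threo mixture | CCOC(=O)C(Oc1c(OC)cc(C2(C)OCCO2)cc1OC)C(O)c1ccc(O[Si](C)(C)C(C)(C)C)c(OC)c1 | intermediate
9 | 3-O-methanesulfonate of 8 (not isolated) | CCOC(=O)C(Oc1c(OC)cc(C2(C)OCCO2)cc1OC)C(OS(C)(=O)=O)c1ccc(O[Si](C)(C)C(C)(C)C)c(OC)c1 | intermediate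
10 | ethyl (2Z)-3-{4-[(tert-butyldimethylsilyl)oxy]-3-methoxyphenyl}-2-[2,6-dimethoxy-4-(2-methyl-1,3-dioxolan-2-yl)phenoxy]prop-2-enoate (aryl cis to aryloxy) | CCOC(=O)/C(Oc1c(OC)cc(C2(C)OCCO2)cc1OC)=C/c1ccc(O[Si](C)(C)C(C)(C)C)c(OC)c1 | intermediate
11 | (2Z)-3-{4-[(tert-butyldimethylsilyl)oxy]-3-methoxyphenyl}-2-[2,6-dimethoxy-4-(2-methyl-1,3-dioxolan-2-yl)phenoxy]prop-2-en-1-ol | OC/C(Oc1c(OC)cc(C2(C)OCCO2)cc1OC)=C/c1ccc(O[Si](C)(C)C(C)(C)C)c(OC)c1 | intermediate
12 | tert-butyl{[(2Z)-3-{4-[(tert-butyldimethylsilyl)oxy]-3-methoxyphenyl}-2-[2,6-dimethoxy-4-(2-methyl-1,3-dioxolan-2-yl)phenoxy]prop-2-en-1-yl]oxy}dimethylsilane | CC(C)(C)[Si](C)(C)OC/C(Oc1c(OC)cc(C2(C)OCCO2)cc1OC)=C/c1ccc(O[Si](C)(C)C(C)(C)C)c(OC)c1 | intermediate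
13 | alkyl(isopinocampheyl)borane from 12: B–H on C7 in the position later taken by OH, H on C8 syn to it, isopinocampheyl from (−)-α-pinene (not isolated) | COc1cc([C@@H](B[C@H]2C[C@H]3C[C@@H]([C@@H]2C)C3(C)C)[C@H](CO[Si](C)(C)C(C)(C)C)Oc4c(OC)cc(C5(C)OCCO5)cc4OC)ccc1O[Si](C)(C)C(C)(C)C | intermediate
14 | (1R,2S)-3-[(tert-butyldimethylsilyl)oxy]-1-{4-[(tert-butyldimethylsilyl)oxy]-3-methoxyphenyl}-2-[2,6-dimethoxy-4-(2-methyl-1,3-dioxolan-2-yl)phenoxy]propan-1-ol | COc1cc([C@@H](O)[C@H](CO[Si](C)(C)C(C)(C)C)Oc2c(OC)cc(C3(C)OCCO3)cc2OC)ccc1O[Si](C)(C)C(C)(C)C | intermediate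
15 | (1R,2S)-2-[2,6-dimethoxy-4-(2-methyl-1,3-dioxolan-2-yl)phenoxy]-1-(4-hydroxy-3-methoxyphenyl)propane-1,3-diol (not isolated) | COc1cc([C@@H](O)[C@H](CO)Oc2c(OC)cc(C3(C)OCCO3)cc2OC)ccc1O | intermediate
16 | 1-(4-{[(1R,2S)-1,3-dihydroxy-1-(4-hydroxy-3-methoxyphenyl)propan-2-yl]oxy}-3,5-dimethoxyphenyl)ethan-1-one (CNP0242981.1) | COc1cc([C@@H](O)[C@H](CO)Oc2c(OC)cc(C(C)=O)cc2OC)ccc1O | target

**Step count and risks**

Total steps: 9. Longest linear sequence: 8 (1 → 3 → 4 → 8 → 10 → 11 → 12 → 14 → 16); step 3 (5 → 6) is a one-step side branch.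

Three steps most likely to fail:

Step 8 (the proposed new hydroboration). Risks are incomplete face selectivity, β-aryloxy elimination from borane 13 if it warms before oxidation, and any E alkene carried over (it would give the threo isomer). The ee is measured by chiral HPLC or Mosher ester; if the sense is opposite to the prediction, the (+)-α-pinene reagent is used. Fallback, known chemistry without hydroboration, sets out from 8 and comes back to the route at 16. The lithium-enolate aldol that gives 8 is erythro-selective, as in the classical β-O-4 model synthesis. LiBH4 in THF/MeOH at 0 °C reduces the ester of 8, and the racemic erythro 1-ArA-2-(ArB-oxy)propane-1,3-diol F1 is separated from its threo isomer on silica. Its enantiomers are separated by preparative chiral SFC on a polysaccharide phase to give the (1R,2S)-diol F2, which is converted into 16 under the step 9 conditions.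

Step 5 (alkene geometry). The Z/E ratio of the E1cB elimination may be lower than expected with the bulky 2,6-dimethoxyaryloxy group, and only Z leads to erythro. Fallback sets out from 1 and comes back at 10, building the alkene by olefination instead of elimination. Rh2(OAc)4-catalysed O–H insertion of the carbene from triethyl diazophosphonoacetate into the phenol of 1 (toluene, 80 °C) gives ethyl 2-(4-acetyl-2,6-dimethoxyphenoxy)-2-(diethoxyphosphoryl)acetate F3. Noyori ketalisation as in step 2 gives the dioxolane phosphonate F4. Horner–Wadsworth–Emmons olefination of 6 with F4 (NaH, THF, 0 °C → rt) gives 10, Z-major as for other 2-alkoxyphosphonoacetates.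

Step 9 (global deprotection). The free p-hydroxybenzyl alcohol of 15 can ionise at C7 in acid, which would epimerise it or form a quinone methide. Fallback sets out from 14 and comes back at 16, with the order of unmasking changed so that acid never meets the free phenol. The dioxolane is hydrolysed first (PPTS, THF/H2O, 40 °C) to the bis-silylated ketone F5, and both silyl ethers are then cleaved with AcOH-buffered TBAF (THF, 0 °C) to give 16.

**Further compounds**

F1 | step 8 | racemic erythro (1R*,2S*)-1-{4-[(tert-butyldimethylsilyl)oxy]-3-methoxyphenyl}-2-[2,6-dimethoxy-4-(2-methyl-1,3-dioxolan-2-yl)phenoxy]propane-1,3-diol (1:1 pair of enantiomers) | COc1cc([C@@H](O)[C@H](CO)Oc2c(OC)cc(C3(C)OCCO3)cc2OC)ccc1O[Si](C)(C)C(C)(C)C.COc1cc([C@H](O)[C@@H](CO)Oc2c(OC)cc(C3(C)OCCO3)cc2OC)ccc1O[Si](C)(C)C(C)(C)C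
F2 | step 8 | (1R,2S)-1-{4-[(tert-butyldimethylsilyl)oxy]-3-methoxyphenyl}-2-[2,6-dimethoxy-4-(2-methyl-1,3-dioxolan-2-yl)phenoxy]propane-1,3-diol | COc1cc([C@@H](O)[C@H](CO)Oc2c(OC)cc(C3(C)OCCO3)cc2OC)ccc1O[Si](C)(C)C(C)(C)C
F3 | step 5 | ethyl 2-(4-acetyl-2,6-dimethoxyphenoxy)-2-(diethoxyphosphoryl)acetate (racemic) | CCOC(=O)C(Oc1c(OC)cc(C(C)=O)cc1OC)P(=O)(OCC)OCC
F4 | step 5 | ethyl 2-(diethoxyphosphoryl)-2-[2,6-dimethoxy-4-(2-methyl-1,3-dioxolan-2-yl)phenoxy]acetate (racemic) | CCOC(=O)C(Oc1c(OC)cc(C2(C)OCCO2)cc1OC)P(=O)(OCC)OCC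
F5 | step 9 | 1-(4-{[(1R,2S)-3-[(tert-butyldimethylsilyl)oxy]-1-{4-[(tert-butyldimethylsilyl)oxy]-3-methoxyphenyl}-1-hydroxypropan-2-yl]oxy}-3,5-dimethoxyphenyl)ethan-1-one | COc1cc([C@@H](O)[C@H](CO[Si](C)(C)C(C)(C)C)Oc2c(OC)cc(C(C)=O)cc2OC)ccc1O[Si](C)(C)C(C)(C)C
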